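**Retrosynthetic overview**

- The target is reached by removing one tert-butyl enol ether and two aryl silyl ethers from (R)-butenolide 21. C5, the only stereocentre, is set by a cinchona-catalysed asymmetric 1,3-proton shift (C3–H to C5–H) on the deconjugated furan-2(3H)-one 20.
- The butenolide is the only ring formed. It comes from thermal ring expansion of hydroxycyclobutenone 15: the cyclobutenone C1–C4 bond opens to a hydroxy vinylketene and the C4 hydroxyl adds to the ketene carbon, making the lactone O1–C2 bond.
- The strategy rests on the lactone ring O1–C2(=O)–C3(OH)=C4(aryl)–C5(H)(benzyl). Its four contiguous carbons C2 to C5, oxygenated at C2, C3 and C5, are the four ring carbons of di-tert-butyl squarate.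
- Cyclobutenone 15 comes from the squarate by benzylic Grignard addition (C5–CH2 bond), O-silylation, aryllithium addition (C4–aryl bond) and acid-induced 1,3-carbonyl transposition.
- Benzylic chloride 6 comes from 4-hydroxybenzaldehyde by ortho C-prenylation, silylation, reduction and chlorination.

Key step: step 8

Abbreviations used in names: TBS = tert-butyldimethylsilyl; ArS = 4-(TBS-oxy)phenyl; BnS = 4-(TBS-oxy)-3-(3-methylbut-2-en-1-yl)benzyl.

Assumption: (4-bromophenoxy)(tert-butyl)dimethylsilane 11 is taken as a purchased material; it is otherwise one silylation step from 4-bromophenol.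

Assumption: the facial sense of the catalyst in step 10 cannot be carried over with confidence from simpler butenolides. The catalyst is taken to be the pseudoenantiomer, quinine- or quinidine-derived, that gives (R)-C5 in a trial run.

**Route**

Step 1
Reactants: 1 4-hydroxybenzaldehyde; 2 prenyl bromide (1-bromo-3-methylbut-2-ene)
Product: 3 4-hydroxy-3-(3-methylbut-2-en-1-yl)benzaldehyde
Conditions: aq. KOH (10%), rt; chromatography
Reagents that add atoms: none
Why: Ortho C-alkylation of a phenoxide in water, where hydrogen bonding shields the oxygen and the para position is blocked by the formyl group, should give the mono-C-prenyl phenol, with the O-prenyl ether and the 3,5-diprenyl compound removed by chromatography.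

Step 2
Reactants: 3 4-hydroxy-3-(3-methylbut-2-en-1-yl)benzaldehyde
Product: 4 4-(TBS-oxy)-3-(3-methylbut-2-en-1-yl)benzaldehyde
Conditions: TBSCl, imidazole, DMF, rt
Reagents that add atoms: tert-butyldimethylsilyl chloride, CC(C)(C)[Si](C)(C)Cl
Why: Imidazole-promoted silylation of a phenol is routine and masks the acidic OH before the organometallic steps.

Step 3
Reactants: 4 4-(TBS-oxy)-3-(3-methylbut-2-en-1-yl)benzaldehyde
Product: 5 [4-(TBS-oxy)-3-(3-methylbut-2-en-1-yl)phenyl]methanol
Conditions: NaBH4, THF/MeOH (4:1), 0 °C, short reaction time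
Reagents that add atoms: none
Why: Borohydride reduction of an aryl aldehyde is fast at 0 °C, which should leave the aryl silyl ether and the prenyl alkene untouched.

Step 4
Reactants: 5 [4-(TBS-oxy)-3-(3-methylbut-2-en-1-yl)phenyl]methanol
Product: 6 tert-butyl[4-(chloromethyl)-2-(3-methylbut-2-en-1-yl)phenoxy]dimethylsilane
Conditions: PPh3, N-chlorosuccinimide (premixed), THF, 0 °C → rt
Reagents that add atoms: N-chlorosuccinimide, O=C1CCC(=O)N1Cl
Why: Appel-type chlorination through the alkoxyphosphonium salt runs under neutral conditions, so neither the trisubstituted alkene nor the silyl ether should suffer, and the chloride is preferred over the bromide to limit Wurtz coupling in step 5.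

Step 5
Reactants: 6 tert-butyl[4-(chloromethyl)-2-(3-methylbut-2-en-1-yl)phenoxy]dimethylsilane; 7 di-tert-butyl squarate (3,4-di-tert-butoxycyclobut-3-ene-1,2-dione)
Product: 9 rac-4-BnS-2,3-di-tert-butoxy-4-hydroxycyclobut-2-en-1-one, via benzylic Grignard reagent 8 (not isolated)
Conditions: Mg turnings (I2 cat.), Et2O, 0 °C, slow addition of 6; then 7, THF, −78 °C; then H2O, −78 °C → rt
Reagents that add atoms: none
Why: Grignard formation followed by 1,2-addition to one of the two equivalent squarate carbonyls should stop at mono-addition, because the alkoxide and the vinylogous-ester character of the remaining carbonyl deactivate it; the new carbinol centre is racemic and is later lost as a stereocentre.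

Step 6
Reactants: 9 rac-4-BnS-2,3-di-tert-butoxy-4-hydroxycyclobut-2-en-1-one
Product: 10 rac-4-BnS-2,3-di-tert-butoxy-4-(trimethylsilyloxy)cyclobut-2-en-1-one
Conditions: TMSCl, imidazole, DMF, 0 °C
Reagents that add atoms: trimethylsilyl chloride, C[Si](C)(C)Cl
Why: Silylation of the tertiary alcohol keeps it from quenching the aryllithium and from ionising in the acid step, and the trimethylsilyl group is chosen because dilute acid removes it later.

Step 7
Reactants: 10 rac-4-BnS-2,3-di-tert-butoxy-4-(trimethylsilyloxy)cyclobut-2-en-1-one; 11 (4-bromophenoxy)(tert-butyl)dimethylsilane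
Product: 15 rac-4-BnS-2-tert-butoxy-4-hydroxy-3-ArS-cyclobut-2-en-1-one, via aryllithium 12 (not isolated), via lithium alkoxide adduct 13 (not isolated), via trimethylsilyl ether 14 (not isolated)
Conditions: 11, n-BuLi, THF, −78 °C; 10, −78 °C; then 0.5 M aq. HCl, THF, 0 °C, brief
Reagents that add atoms: water, O
Why: Bromine–lithium exchange and 1,2-addition to the remaining carbonyl give a tertiary alcohol that is benzylic to the electron-rich ring and allylic to the enol ether, so dilute acid should ionise it, water should add at the tert-butoxy-bearing allyl terminus and loss of tert-butanol should unveil the transposed ketone (the known squarate 1,3-carbonyl transposition), while the same acid cleaves the trimethylsilyl ether and is too weak to ionise the C4 hydroxyl of 15, whose cation would sit next to the carbonyl.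

Step 8
Reactants: 15 rac-4-BnS-2-tert-butoxy-4-hydroxy-3-ArS-cyclobut-2-en-1-one
Product: 18 rac-5-BnS-3-tert-butoxy-4-ArS-furan-2(5H)-one, via hydroxy vinylketene 16 (not isolated), via 2-hydroxyfuran tautomer 17 (not isolated)
Conditions: p-xylene (0.02 M), 138 °C, Ar; then Et3N (cat.), rt
Reagents that add atoms: none
Why: Heat should drive a reversible conrotatory four-electron electrocyclic opening of the strained cyclobutenone C1–C4 bond, and the rotamer with the C4 hydroxyl turned inward, (Z)-ketene 16, is drained irreversibly because its O–H adds to the ketene carbon, making the lactone O1–C2 bond. The closest known reaction type is the thermal ring expansion of squarate-derived 4-alkyl-4-hydroxycyclobutenones to furan-2(5H)-ones. The five-membered ring closes in a 5-exo-dig mode with respect to the ketene C=O, giving 2-hydroxyfuran 17, which tautomerises to the conjugated furan-2(5H)-one, the trace of Et3N completing this shift. The only new stereocentre, C5, arises in that proton shift without control and is therefore racemic; it is corrected in steps 9 and 10. The selectivity needed is regiochemical (tert-butoxy at C3, aryl at C4) and is fixed by the order of the two additions to the squarate, which leaves the tert-butoxy carbon α and the aryl carbon β to the ring carbonyl. Chemoselectivity rests on the sp3 benzyl group at the carbinol carbon, which offers the outward-hydroxyl ketene no six-electron closure, so that rotamer can only reclose to 15.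

Step 9
Reactants: 18 rac-5-BnS-3-tert-butoxy-4-ArS-furan-2(5H)-one
Product: 20 rac-5-BnS-3-tert-butoxy-4-ArS-furan-2(3H)-one, via lithium furanolate 19 (not isolated)
Conditions: LiN(SiMe3)2 (1.1 equiv), THF, −78 °C; inverse quench into AcOH/THF, −78 °C; cold neutral work-up
Reagents that add atoms: none
Why: γ-Deprotonation at C5 gives the aromatic 2-furanolate, and kinetic protonation of such dienolates occurs at the α-carbon (C3), so the deconjugated enol lactone should result (deconjugative protonation); the C3 centre is racemic and is erased in step 10.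

Step 10
Reactants: 20 rac-5-BnS-3-tert-butoxy-4-ArS-furan-2(3H)-one
Product: 21 (R)-5-BnS-3-tert-butoxy-4-ArS-furan-2(5H)-one
Conditions: 9-O-(9-phenanthryl)cupreine or 9-O-(9-phenanthryl)cupreidine (10 mol %, whichever leads to (R)-C5), CH2Cl2, −20 °C; stopped at full conversion
Reagents that add atoms: none
Why: In the cinchona-catalysed asymmetric isomerisation of β,γ- to α,β-unsaturated butenolides the quinuclidine nitrogen removes the C3 proton and the chiral ammonium ion, held to the dienolate by the 6′-OH, returns it to one face of C5, so C5 is set by the catalyst while conjugation with the carbonyl and the aryl ring drives the shift.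

Step 11
Reactants: 21 (R)-5-BnS-3-tert-butoxy-4-ArS-furan-2(5H)-one
Product: 22 (R)-5-BnS-3-hydroxy-4-ArS-furan-2(5H)-one
Conditions: CF3CO2H/CH2Cl2 (1:4), 0 °C, N2 sweep, brief
Reagents that add atoms: none
Why: Acidolysis of the tert-butyl enol ether with loss of isobutene should free the C3 enol while the phenols stay silylated, which blocks cyclisation of the ortho-prenyl phenol to a chroman, and C5 is not epimerised under acid.

Step 12
Reactants: 22 (R)-5-BnS-3-hydroxy-4-ArS-furan-2(5H)-one
Product: 23 (R)-3-hydroxy-5-[4-hydroxy-3-(3-methylbut-2-en-1-yl)benzyl]-4-(4-hydroxyphenyl)furan-2(5H)-one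
Conditions: Bu4NF/AcOH (1:1), THF, 0 °C; work-up at pH 4
Reagents that add atoms: none
Why: Fluoride cleaves both aryl silyl ethers rapidly, and the acetic acid buffer keeps the enol and the phenols protonated so that C5 is not deprotonated and the prenyl phenol does not cyclise.

**Compound list**

1 | 4-hydroxybenzaldehyde | O=Cc1ccc(O)cc1 | starting material
2 | prenyl bromide | CC(C)=CCBr | starting material
3 | 4-hydroxy-3-(3-methylbut-2-en-1-yl)benzaldehyde | CC(C)=CCc1cc(C=O)ccc1O | intermediate
4 | 4-(TBS-oxy)-3-(3-methylbut-2-en-1-yl)benzaldehyde | CC(C)=CCc1cc(C=O)ccc1O[Si](C)(C)C(C)(C)C | intermediate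
5 | [4-(TBS-oxy)-3-(3-methylbut-2-en-1-yl)phenyl]methanol | CC(C)=CCc1cc(CO)ccc1O[Si](C)(C)C(C)(C)C | intermediate
6 | tert-butyl[4-(chloromethyl)-2-(3-methylbut-2-en-1-yl)phenoxy]dimethylsilane | CC(C)=CCc1cc(CCl)ccc1O[Si](C)(C)C(C)(C)C | intermediate
7 | di-tert-butyl squarate | CC(C)(C)OC1=C(OC(C)(C)C)C(=O)C1=O | starting material
8 | [4-(TBS-oxy)-3-(3-methylbut-2-en-1-yl)benzyl]magnesium chloride | CC(C)=CCc1cc(C[Mg]Cl)ccc1O[Si](C)(C)C(C)(C)C | intermediate
9 | rac-4-BnS-2,3-di-tert-butoxy-4-hydroxycyclobut-2-en-1-one | O=C1C(OC(C)(C)C)=C(OC(C)(C)C)C1(O)Cc1ccc(O[Si](C)(C)C(C)(C)C)c(CC=C(C)C)c1 | intermediate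
10 | rac-4-BnS-2,3-di-tert-butoxy-4-(trimethylsilyloxy)cyclobut-2-en-1-one | O=C1C(OC(C)(C)C)=C(OC(C)(C)C)C1(O[Si](C)(C)C)Cc1ccc(O[Si](C)(C)C(C)(C)C)c(CC=C(C)C)c1 | intermediate
11 | (4-bromophenoxy)(tert-butyl)dimethylsilane | CC(C)(C)[Si](C)(C)Oc1ccc(Br)cc1 | starting material
12 | [4-(TBS-oxy)phenyl]lithium | [Li]c1ccc(O[Si](C)(C)C(C)(C)C)cc1 | intermediate
13 | lithium 1-ArS-4-BnS-2,3-di-tert-butoxy-4-(trimethylsilyloxy)cyclobut-2-en-1-olate (diastereomer mixture) | [Li+].[O-]C1(c2ccc(O[Si](C)(C)C(C)(C)C)cc2)C(OC(C)(C)C)=C(OC(C)(C)C)C1(O[Si](C)(C)C)Cc1ccc(O[Si](C)(C)C(C)(C)C)c(CC=C(C)C)c1 | intermediate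
14 | rac-4-BnS-2-tert-butoxy-3-ArS-4-(trimethylsilyloxy)cyclobut-2-en-1-one | O=C1C(OC(C)(C)C)=C(c2ccc(O[Si](C)(C)C(C)(C)C)cc2)C1(O[Si](C)(C)C)Cc1ccc(O[Si](C)(C)C(C)(C)C)c(CC=C(C)C)c1 | intermediate
15 | rac-4-BnS-2-tert-butoxy-4-hydroxy-3-ArS-cyclobut-2-en-1-one (key-step precursor) | O=C1C(OC(C)(C)C)=C(c2ccc(O[Si](C)(C)C(C)(C)C)cc2)C1(O)Cc1ccc(O[Si](C)(C)C(C)(C)C)c(CC=C(C)C)c1 | intermediate
16 | (Z)-2-tert-butoxy-3-ArS-4-hydroxy-5-aryl-penta-1,3-dien-1-one (hydroxy vinylketene, OH inward) | O=C=C(OC(C)(C)C)/C(c1ccc(O[Si](C)(C)C(C)(C)C)cc1)=C(\O)Cc1ccc(O[Si](C)(C)C(C)(C)C)c(CC=C(C)C)c1 | intermediate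
17 | 5-BnS-3-tert-butoxy-4-ArS-furan-2-ol | Oc1oc(Cc2ccc(O[Si](C)(C)C(C)(C)C)c(CC=C(C)C)c2)c(-c2ccc(O[Si](C)(C)C(C)(C)C)cc2)c1OC(C)(C)C | intermediate
18 | rac-5-BnS-3-tert-butoxy-4-ArS-furan-2(5H)-one (key-step product) | O=C1OC(Cc2ccc(O[Si](C)(C)C(C)(C)C)c(CC=C(C)C)c2)C(c2ccc(O[Si](C)(C)C(C)(C)C)cc2)=C1OC(C)(C)C | intermediate
19 | lithium 5-BnS-3-tert-butoxy-4-ArS-furan-2-olate | [Li+].[O-]c1oc(Cc2ccc(O[Si](C)(C)C(C)(C)C)c(CC=C(C)C)c2)c(-c2ccc(O[Si](C)(C)C(C)(C)C)cc2)c1OC(C)(C)C | intermediate
20 | rac-5-BnS-3-tert-butoxy-4-ArS-furan-2(3H)-one | O=C1OC(Cc2ccc(O[Si](C)(C)C(C)(C)C)c(CC=C(C)C)c2)=C(c2ccc(O[Si](C)(C)C(C)(C)C)cc2)C1OC(C)(C)C | intermediate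
21 | (R)-5-BnS-3-tert-butoxy-4-ArS-furan-2(5H)-one | CC(C)=CCc1cc(C[C@H]2OC(=O)C(OC(C)(C)C)=C2c2ccc(O[Si](C)(C)C(C)(C)C)cc2)ccc1O[Si](C)(C)C(C)(C)C | intermediate
22 | (R)-5-BnS-3-hydroxy-4-ArS-furan-2(5H)-one | CC(C)=CCc1cc(C[C@H]2OC(=O)C(O)=C2c2ccc(O[Si](C)(C)C(C)(C)C)cc2)ccc1O[Si](C)(C)C(C)(C)C | intermediate
23 | (R)-3-hydroxy-5-[4-hydroxy-3-(3-methylbut-2-en-1-yl)benzyl]-4-(4-hydroxyphenyl)furan-2(5H)-one | CC(C)=CCc1cc(C[C@H]2OC(=O)C(O)=C2c2ccc(O)cc2)ccc1O | target

**Step count and risks**

Total step count: 12. Longest linear sequence: 12 steps (1 to 23); compounds 7 and 11 enter as purchased materials.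

Steps most likely to fail:

1. Step 10. The proton shift may be slow, because the catalyst has to remove a hindered C3 proton flanked by the tert-butoxy group and a tetrasubstituted alkene. Facial discrimination in the proton return to C5 may be poor, and uncatalysed or product-epimerising proton transfer may erode the enantiomeric purity. Any conjugated racemate carried over from step 9 lowers it further. The fallback gives up asymmetric proton transfer for resolution and sets out from 18, so it also covers a poor outcome of the deconjugation in step 9. Racemic 18 is separated by preparative supercritical-fluid chromatography on an amylose tris(3,5-dimethylphenylcarbamate) phase (CO2/i-PrOH), which should deliver 21 and its mirror image, (S)-5-BnS-3-tert-butoxy-4-ArS-furan-2(5H)-one F1. F1 is racemised back to 18 with catalytic DBU in THF at rt through the furanolate and recycled. The fallback returns to the route at 21.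

2. Step 8. Thermal opening turns the hydroxyl outward by preference, so the productive inward rotamer is reached only through repeated reversible opening at high temperature. Under those conditions a 1,5-hydrogen shift from the benzylic CH2 to the ketene in the benzyl-inward rotamer, thermal loss of isobutene from the tert-butyl enol ether, or ketene oligomerisation may compete. The fallback changes the mode of activation and sets out from 15. Irradiation of 15 with UV light in MeCN in a flow reactor at ambient temperature opens the ring from the excited state, which turns the hydroxyl inward directly and is known to convert 4-hydroxycyclobutenones into furan-2(5H)-ones without heating. A trace of Et3N then completes the tautomerisation, and the fallback returns at 18 without any new compound.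

3. Step 11. Protonation of the prenyl alkene by the acid may lead to trifluoroacetate addition or to ring closure onto the neighbouring oxygen once its silyl group is lost; the liberated tert-butyl cation may also alkylate the electron-rich rings. The fallback replaces protic acidolysis by silyl exchange and sets out from 21. TBSOTf and 2,6-lutidine in CH2Cl2 (0 °C → rt), a known non-protic conversion of tert-butyl ethers into silyl ethers, should give the tris-silyl ether (R)-5-BnS-3-(TBS-oxy)-4-ArS-furan-2(5H)-one F2 with loss of isobutene. Bu4NF/AcOH in THF at 0 °C then removes all three silyl groups at once, and the fallback returns at 23.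

Further compounds
F1 | step 10 | (S)-5-BnS-3-tert-butoxy-4-ArS-furan-2(5H)-one | CC(C)=CCc1cc(C[C@@H]2OC(=O)C(OC(C)(C)C)=C2c2ccc(O[Si](C)(C)C(C)(C)C)cc2)ccc1O[Si](C)(C)C(C)(C)C
F0 | step 8 | none | none
F2 | step 11 | (R)-5-BnS-3-(TBS-oxy)-4-ArS-furan-2(5H)-one | CC(C)=CCc1cc(C[C@H]2OC(=O)C(O[Si](C)(C)C(C)(C)C)=C2c2ccc(O[Si](C)(C)C(C)(C)C)cc2)ccc1O[Si](C)(C)C(C)(C)C
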